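**Compound numbers used throughout:** 1 aryl aldehyde; 2 aryl alkyne; 3 menthyloxybutenolide; 4 photoadduct; 5 and 6 ring-opened intermediates; 7 cyclobutene-fused lactone; 8 aryl bromide; 9 aryllithium; 10 lactol; 11 2-aryl oxolane fused to the cyclobutene; 12 cyclobutanediol; 13 keto aldehyde; 14 diol; 15 target.

Assumptions on the chemistry: butenolide 3 is taken as the purchasable crystalline (5R) epimer. Lactol 10 and diol 14 are carried as epimer mixtures at the one centre that the following step removes.

## Analysis of the target

Target 15 is a single oxolane (O1, C2–C5) with a 3,4,5-trimethoxyphenyl group on C2, a hydroxymethyl group on C3 and a 2,4,5-trimethoxybenzyl group on C4; C5 is an unsubstituted CH2. The three contiguous stereocentres are 2R,3R,4R, which puts the aryl, hydroxymethyl and benzyl groups all on one face of the ring. This all-cis array is the most crowded diastereomer, so each centre must be set under kinetic control and none may later equilibrate. C2 is a benzylic ether that can ionise in acid, and C3 and C4 become epimerisable whenever their side-chain carbons are carbonyl groups. The sensitive groups are the two electron-rich arenes (the 2,4,5-pattern is easily oxidised and protonated), the benzylic C2–O1 bond (acid, hydrogenolysis) and the primary alcohol. The difficulty is less the bond count than placing three adjacent cis substituents, in one absolute sense, on a ring with no stereochemical anchor. The strategy rests on one feature: the hydroxymethyl carbon on C3 and the benzylic carbon on C4 lie side by side on one face of the C3–C4 bond, where the two sp2 carbons of a cyclobutene fused to C3–C4 would be. O1, C2 and C5 map at the same time onto a γ-lactone (C2 the carbonyl carbon, C5 the acetal carbon), so a butenolide–alkyne [2+2] photoadduct holds the whole oxolane with both arms locked cis.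

## Retrosynthetic reasoning

**15 from 14.** The benzylic C–H bond on the C4 arm is traced back to a C–OH bond. A benzylic alcohol next to an ortho,para-dimethoxylated ring is the easiest position in the molecule to ionise and reduce. This lets the C4 arm be carried at a higher oxidation level until the end.

**14 from 12 via 13, and 12 from 11.** The hydroxymethyl carbon and the benzylic carbinol carbon are joined to a C=C bond, which gives the cyclobutene of 11. In the forward sense the alkene is dihydroxylated to 12, the glycol is cleaved to keto aldehyde 13, and 13 is reduced at once to 14. The cut is made here because the cyclobutene is a latent pair of cis one-carbon arms at the right oxidation levels (one CH, one C–aryl). While the four-membered ring is intact, C3 and C4 cannot epimerise.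

**11 from 10, and 10 from 7 and 9.** The C2–aryl bond and the C2–H bond are cut, leading back to lactone 7 and aryllithium 9, which is made from bromide 8. The forward sequence is 1,2-addition to the lactone, then ionisation of lactol 10 and hydride delivery. The folded bicycle should admit hydride only from its convex face, anti to the cyclobutene, which places the aryl group cis to the two arms. C2 is therefore set by the shape of the ring system and not by a reagent.

**7 from 4 via 5 and 6.** The C5 methylene is traced back to the acetal carbon that carries the menthyloxy auxiliary. The auxiliary is removed before the aryl group is introduced. In acylal 4 the tetrahedral adduct of an aryllithium could collapse with loss of the ring oxygen and then of the auxiliary alkoxide, releasing an aldehyde that would add a second aryl group. The plain lactone 7 has no such exit. Forward, saponification unmasks aldehyde 5, which is reduced as it forms to 6, and acid recloses the ring. The lactone carbonyl stays at C2 and the former acetal carbon becomes C5.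

**4 from 2 and 3 (key disconnection).** The C3–CH and C4–C(aryl) bonds are cut in a retro-[2+2] sense, giving butenolide 3 and alkyne 2. Two skeletal bonds, one ring and two stereocentres are gained in one step from two simple partners. The forward reaction must orient the alkyne head-to-tail (aryl-bearing carbon on the β-carbon) and add it anti to the menthyloxy group.

**2 from 1; 3 and 8 purchased.** The alkyne carbon–carbon triple bond is made by one-carbon homologation of aldehyde 1. The precursors of the key step are therefore one step from commercial material, and the risk of the route sits in the photocycloaddition.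

## Alternatives that were turned down

**Alternative 1: ring-closing metathesis, then hydrogenation.**
- Disconnection: the C3=C4 double bond of 2,5-dihydrofuran A1.
- Key step: a ruthenium alkylidene metathesis catalyst closes diene ether A2, which joins an acrylate unit and a 2-benzylallyl unit through the C2–O1–C5 ether. Hydrogen is then added anti to the C2 aryl group and the ester is reduced.
- For it: it is shorter than the chosen route, convergent, and needs no photochemistry or auxiliary. The connectivity of A1 is unambiguous. On step economy and regiochemical certainty it is stronger.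
- Against it: the metathesis must form a tetrasubstituted alkene from two 1,1-disubstituted olefins, one of them an electron-poor acrylate, which is the least favourable case for ruthenium carbenes. C2 of A1 is benzylic, allylic and vinylogously acidic, so it can racemise or the ring can aromatise to a furan. C3 and C4 must then both be set by hydrogenating a tetrasubstituted alkene under the bias of one aryl group, with hydrogenolysis of the allylic and benzylic C–O bonds as a competitor.
- Comparison: the chosen route gives up brevity but fixes the C3–C4 cis relationship by ring fusion instead of by a face-selective hydrogenation.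

**Alternative 2: carbenoid C–H insertion to a furofuranone.**
- Disconnection: the C2–C3 bond.
- Key step: a dirhodium carboxylate decomposes α-diazo lactone A4, and the carbenoid at C3 inserts into the benzylic C–H bond of the trimethoxybenzyl ether to give cis-fused furofuranone A3. The benzylic lactone C–O bond is later reduced and the acid carbon taken to the alcohol.
- For it: the cis C3–C4 relationship is enforced by ring fusion, as in the chosen route. The end game is stronger, because it passes through no epimerisable aldehyde.
- Against it: the aryl group on C2 must end on the concave face of A3, whereas a five-membered insertion transition state tends to place a large group on the convex side. Ylide formation at the ether oxygen and attack of the carbenoid on the electron-rich arenes compete. A4 has two stereocentres and needs its own multi-step enantioselective synthesis, so the risk is not confined to the key step.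
- Comparison: the chosen route obtains the cis aryl group from convex-face hydride delivery and reaches its key-step precursors in one step.

**Alternative 3: cyclopropane-to-dihydrofuran rearrangement, then hydrogenation.**
- Disconnection: the O1–C5 bond of 4,5-dihydrofuran A5.
- Key step: iodide opens the doubly activated cyclopropane A6 at its CH2 group and the enolate oxygen recloses on that carbon to give A5. Hydrogenation of the C2=C3 enol ether anti to the C4 benzyl group and ester reduction follow.
- For it: the ring-forming step is robust and regiochemically certain, and C4 can come from an enantioselective cyclopropanation. On reliability of the ring construction it is stronger than the photocycloaddition.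
- Against it: the double bond of A5 is a tetrasubstituted, push–pull enol ether and is very unreactive to hydrogen. Forcing conditions threaten the benzylic C2–O1 bond that saturation creates. One substituent on C4 must control two new centres, and the resulting all-cis ester on C3 epimerises readily.
- Comparison: the chosen route sets C3 and C4 by ring fusion and C2 by convex-face attack, and does not leave a carbonyl group on C3 for longer than it takes to reduce it.

Key step: step 2

## Route

**Step 1**
Reactants: 1 2,4,5-trimethoxybenzaldehyde
Product: 2 1-ethynyl-2,4,5-trimethoxybenzene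
Conditions: dimethyl (1-diazo-2-oxopropyl)phosphonate, K2CO3, MeOH, 0 °C → rt
Reagents that add atoms: dimethyl (1-diazo-2-oxopropyl)phosphonate (Ohira–Bestmann reagent), CC(=O)C(=[N+]=[N-])P(=O)(OC)OC
Why: Ohira–Bestmann variant of the Seyferth–Gilbert homologation: methanolysis frees the diazomethylphosphonate anion, which adds to the aldehyde in a Horner–Wadsworth–Emmons sense, and loss of N2 with a 1,2-shift gives the terminal alkyne. The carbonate base is mild and the aldehyde has no enolisable position.

**Step 2**
Reactants: 2 1-ethynyl-2,4,5-trimethoxybenzene; 3 (5R)-5-{[(1R,2S,5R)-2-isopropyl-5-methylcyclohexyl]oxy}furan-2(5H)-one [(5R)-5-(l-menthyloxy)furan-2(5H)-one]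
Product: 4 (1S,4R,5S)-4-(l-menthyloxy)-6-(2,4,5-trimethoxyphenyl)-3-oxabicyclo[3.2.0]hept-6-en-2-one (cis-fused; cyclobutene anti to the menthyloxy group; aryl on the cyclobutene carbon bonded to C5, the former β-carbon)
Conditions: hν (medium-pressure Hg lamp, Pyrex filter), acetone (solvent and triplet sensitiser), −20 °C, Ar; 3 in excess (3 equiv), 2 added slowly; chromatography, then crystallisation
Reagents that add atoms: none
Why: Triplet energy transfer from acetone excites butenolide 3; its α-carbon, an electrophilic α-acyl radical centre, bonds to the unsubstituted, nucleophilic terminus of the donor-polarised alkyne 2, giving a triplet 1,4-biradical with an aryl-stabilised vinyl radical that closes onto the β-carbon after spin inversion. The closest known reaction type is the sensitised [2+2] photocycloaddition of 2(5H)-furanones, 5-alkoxy ones included, with alkynes to cyclobutene-fused lactones. The four-membered ring closes by combination of the two radical termini and can only be cis-fused to the five-membered lactone, which fixes the relative configuration of the new centres C1 and C5. Their absolute sense comes from the existing acetal centre: the bulky menthyloxy group on C4 shields one face of the planar butenolide, so both bonds form anti to it. Three selectivities are needed: head-to-tail orientation, which rests on the polarisation of the alkyne by the 2,4,5-trimethoxyphenyl donor; anti facial attack, which rests on the auxiliary; and excitation of 3 rather than 2, which is why acetone is the solvent, 3 is in excess and 2 is kept dilute. Head-to-head and syn adducts are expected as minor isomers and must be removed at this stage, because loss of the acetal centre in step 3 would turn the syn adduct into the enantiomeric series.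

**Step 3**
Reactants: 4 (1S,4R,5S)-4-(l-menthyloxy)-6-(2,4,5-trimethoxyphenyl)-3-oxabicyclo[3.2.0]hept-6-en-2-one
Product: 7 (1S,5S)-6-(2,4,5-trimethoxyphenyl)-3-oxabicyclo[3.2.0]hept-6-en-2-one, via sodium formylcyclobutenecarboxylate 5 (not isolated), via sodium hydroxymethylcyclobutenecarboxylate 6 (not isolated)
Conditions: NaBH4 (present from the start), aq NaOH added dropwise, EtOH/THF, 0 °C; then 1 M HCl to pH 2, 0 °C → rt
Reagents that add atoms: sodium hydroxide, [Na+].[OH-] (its oxygen enters the carboxyl group; one of the two carboxyl oxygens is lost again as water on lactonisation)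
Why: Saponification of the acylal-type lactone releases the auxiliary and unmasks aldehyde 5, which NaBH4 reduces as it forms to 6; acid then closes the cis hydroxy acid to the γ-lactone. This reductive removal of a 5-alkoxy group keeps the carbonyl at C2 and turns the acetal carbon into the C5 methylene. No ring stereocentre is touched, and only the cis-fused lactone can reclose.

**Step 4**
Reactants: 7 (1S,5S)-6-(2,4,5-trimethoxyphenyl)-3-oxabicyclo[3.2.0]hept-6-en-2-one; 8 5-bromo-1,2,3-trimethoxybenzene
Product: 10 (1S,5S)-2-(3,4,5-trimethoxyphenyl)-6-(2,4,5-trimethoxyphenyl)-3-oxabicyclo[3.2.0]hept-6-en-2-ol (lactol; both C2 anomers in equilibrium with the hydroxy ketone), via 3,4,5-trimethoxyphenyllithium 9 (not isolated)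
Conditions: 8, n-BuLi, THF, −78 °C; then added to 7, THF, −78 °C; aq NH4Cl
Reagents that add atoms: none
Why: Bromine–lithium exchange gives 9, and its 1,2-addition to the γ-lactone at −78 °C stops at the lithium hemiketal, which is protonated to the lactol. Unlike acylal 4, lactone 7 offers the tetrahedral adduct no good leaving group, and inverse addition limits double addition.

**Step 5**
Reactants: 10 (1S,5S)-2-(3,4,5-trimethoxyphenyl)-6-(2,4,5-trimethoxyphenyl)-3-oxabicyclo[3.2.0]hept-6-en-2-ol
Product: 11 (1S,2R,5S)-2-(3,4,5-trimethoxyphenyl)-6-(2,4,5-trimethoxyphenyl)-3-oxabicyclo[3.2.0]hept-6-ene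
Conditions: Et3SiH, BF3·OEt2, CH2Cl2, −78 → −40 °C; aq NaHCO3
Reagents that add atoms: none
Why: Ionic hydrogenation of a lactol: the Lewis acid ionises C2–OH to the aryl-stabilised cyclic oxocarbenium ion and the silane transfers hydride. Hydride should approach the convex face of the folded bicycle, anti to the cyclobutene on the neighbouring carbon, so the aryl group ends cis to the cyclobutene carbons and C2 is set as R.

**Step 6**
Reactants: 11 (1S,2R,5S)-2-(3,4,5-trimethoxyphenyl)-6-(2,4,5-trimethoxyphenyl)-3-oxabicyclo[3.2.0]hept-6-ene
Product: 12 (1R,2R,5R,6S,7S)-2-(3,4,5-trimethoxyphenyl)-6-(2,4,5-trimethoxyphenyl)-3-oxabicyclo[3.2.0]heptane-6,7-diol (both hydroxyls on the convex face, anti to the oxolane ring)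
Conditions: OsO4 (cat.), NMO, acetone/H2O, 0 °C → rt
Reagents that add atoms: osmium tetroxide, O=[Os](=O)(=O)=O (delivers both oxygen atoms to the alkene); 4-methylmorpholine N-oxide, C[N+]1([O-])CCOCC1, and water, O (restore the catalyst, so that in the net equation one hydroxyl oxygen comes from each)
Why: Upjohn dihydroxylation: OsO4 adds suprafacially to the strained, electron-rich cyclobutene from its open convex face and leaves the arenes and the benzylic ether alone. The two new centres are erased in step 7.

**Step 7**
Reactants: 12 (1R,2R,5R,6S,7S)-2-(3,4,5-trimethoxyphenyl)-6-(2,4,5-trimethoxyphenyl)-3-oxabicyclo[3.2.0]heptane-6,7-diol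
Product: 14 {(2R,3R,4R)-4-[hydroxy(2,4,5-trimethoxyphenyl)methyl]-2-(3,4,5-trimethoxyphenyl)oxolan-3-yl}methanol (both carbinol epimers), via keto aldehyde 13 (not isolated)
Conditions: NaIO4 on silica gel, CH2Cl2, 0 °C; filter; then NaBH4, MeOH, −20 → 0 °C
Reagents that add atoms: none
Why: Periodate glycol cleavage of the cis cyclobutane-1,2-diol relieves ring strain and gives keto aldehyde 13 under neutral conditions. Because C3 and C4 of 13 are α to carbonyl groups, it is reduced at once with NaBH4; the new carbinol centre is removed in step 8.

**Step 8**
Reactants: 14 {(2R,3R,4R)-4-[hydroxy(2,4,5-trimethoxyphenyl)methyl]-2-(3,4,5-trimethoxyphenyl)oxolan-3-yl}methanol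
Product: 15 [(2R,3R,4R)-2-(3,4,5-trimethoxyphenyl)-4-(2,4,5-trimethoxybenzyl)oxolan-3-yl]methanol
Conditions: Et3SiH (excess), CF3CO2H, CH2Cl2, −40 → 0 °C; then K2CO3, MeOH
Reagents that add atoms: none
Why: Ionic hydrogenation: the acid ionises the secondary benzylic alcohol to a cation stabilised by the ortho- and para-methoxy groups, and the silane transfers hydride. The C2–O1 ether bears the less donating 3,4,5-trimethoxyphenyl group and should ionise much more slowly; the basic methanol work-up cleaves any trifluoroacetate of the primary alcohol.

## Compound list

1 | 2,4,5-trimethoxybenzaldehyde | COc1cc(OC)c(OC)cc1C=O | starting material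
2 | 1-ethynyl-2,4,5-trimethoxybenzene | COc1cc(OC)c(OC)cc1C#C | intermediate
3 | (5R)-5-(l-menthyloxy)furan-2(5H)-one | O=C1C=C[C@H](O[C@@H]2C[C@H](C)CC[C@H]2C(C)C)O1 | starting material
4 | (1S,4R,5S)-4-(l-menthyloxy)-6-(2,4,5-trimethoxyphenyl)-3-oxabicyclo[3.2.0]hept-6-en-2-one | COc1cc(OC)c(OC)cc1C1=C[C@@H]2C(=O)O[C@@H](O[C@@H]3C[C@H](C)CC[C@H]3C(C)C)[C@H]12 | intermediate
5 | sodium (1S,4S)-4-formyl-3-(2,4,5-trimethoxyphenyl)cyclobut-2-ene-1-carboxylate | [Na+].[O-]C(=O)[C@H]1C=C(c2cc(OC)c(OC)cc2OC)[C@H]1C=O | intermediate (not isolated)
6 | sodium (1S,4S)-4-(hydroxymethyl)-3-(2,4,5-trimethoxyphenyl)cyclobut-2-ene-1-carboxylate | [Na+].[O-]C(=O)[C@H]1C=C(c2cc(OC)c(OC)cc2OC)[C@H]1CO | intermediate (not isolated)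
7 | (1S,5S)-6-(2,4,5-trimethoxyphenyl)-3-oxabicyclo[3.2.0]hept-6-en-2-one | O=C1OC[C@H]2[C@@H]1C=C2c1cc(OC)c(OC)cc1OC | intermediate
8 | 5-bromo-1,2,3-trimethoxybenzene | COc1cc(Br)cc(OC)c1OC | starting material
9 | (3,4,5-trimethoxyphenyl)lithium | [Li]c1cc(OC)c(OC)c(OC)c1 | intermediate (not isolated)
10 | (1S,5S)-2-(3,4,5-trimethoxyphenyl)-6-(2,4,5-trimethoxyphenyl)-3-oxabicyclo[3.2.0]hept-6-en-2-ol (C2 anomers) | COc1cc(cc(OC)c1OC)C1(O)OC[C@H]2[C@@H]1C=C2c1cc(OC)c(OC)cc1OC | intermediate
11 | (1S,2R,5S)-2-(3,4,5-trimethoxyphenyl)-6-(2,4,5-trimethoxyphenyl)-3-oxabicyclo[3.2.0]hept-6-ene | COc1cc(cc(OC)c1OC)[C@@H]1OC[C@H]2[C@@H]1C=C2c1cc(OC)c(OC)cc1OC | intermediate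
12 | (1R,2R,5R,6S,7S)-2-(3,4,5-trimethoxyphenyl)-6-(2,4,5-trimethoxyphenyl)-3-oxabicyclo[3.2.0]heptane-6,7-diol | COc1cc(cc(OC)c1OC)[C@@H]1OC[C@H]2[C@@H]1[C@H](O)[C@@]2(O)c1cc(OC)c(OC)cc1OC | intermediate
13 | (2R,3S,4R)-2-(3,4,5-trimethoxyphenyl)-4-(2,4,5-trimethoxybenzoyl)oxolane-3-carbaldehyde | COc1cc(cc(OC)c1OC)[C@@H]1OC[C@H](C(=O)c2cc(OC)c(OC)cc2OC)[C@@H]1C=O | intermediate (not isolated)
14 | {(2R,3R,4R)-4-[hydroxy(2,4,5-trimethoxyphenyl)methyl]-2-(3,4,5-trimethoxyphenyl)oxolan-3-yl}methanol (carbinol epimers) | COc1cc(cc(OC)c1OC)[C@@H]1OC[C@H](C(O)c2cc(OC)c(OC)cc2OC)[C@@H]1CO | intermediate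
15 | [(2R,3R,4R)-2-(3,4,5-trimethoxyphenyl)-4-(2,4,5-trimethoxybenzyl)oxolan-3-yl]methanol | COc1cc(OC)c(OC)cc1C[C@H]1CO[C@@H](c2cc(OC)c(OC)c(OC)c2)[C@H]1CO | target

## Step count and least certain steps

Total: 8 steps. Longest linear sequence: 8 steps (1 → 2 → 4 → 7 → 10 → 11 → 12 → 14 → 15). Compounds 3 and 8 are purchased, and 9 is made in the flask of step 4.

**Step 2 (key step).**
- What may go wrong: poor orientational control is the most likely failure. If the first bond forms between the β-carbon of 3 and the alkyne terminus, the more stabilised biradical results and closes head-to-head. The excitation may also be diverted to alkyne 2, which absorbs near the irradiation window and is the likely triplet energy acceptor; an alkyne triplet would attack the β-carbon and give the same wrong orientation. Facial selectivity by a single acetal substituent is likely to be incomplete, and the styrene-type product can undergo secondary photoreactions at high conversion.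
- Fallback, from 3 back to 4: photocycloaddition of 3 with 1,1-diethoxyethene, a ketene acetal whose head-to-tail addition to butenolides is established, gives the cis-fused cyclobutanone diethyl acetal F1, with diastereomers separated at this stage. Mild acid hydrolysis (p-TsOH, wet acetone) gives the cyclobutanone F2. Kinetic enolisation toward the CH2 group (KN(SiMe3)2, PhNTf2, THF, −78 °C) gives the cyclobutenyl triflate F3. Suzuki–Miyaura coupling with 2,4,5-trimethoxyphenylboronic acid (Pd(PPh3)4, anhydrous K3PO4, dioxane, 50 °C) returns to 4 with the aryl group fixed on the correct carbon.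

**Step 5.**
- What may go wrong: acid-promoted attack on the electron-rich aryl cyclobutene (protonation followed by hydride capture or cationic rearrangement) may compete with ionisation of the lactol, because both sites are activated by methoxyarenes. Hydride delivery to the concave face is less likely.
- Fallback, from 10 back to 11: NaBH4 reduction of 10 through its hydroxy ketone tautomer gives the diol, from which the (R)-carbinol F4 is separated; the other epimer is returned to 10 by MnO2 oxidation. Selective sulfonylation of the primary hydroxyl (TsCl, pyridine, 0 °C) gives the monotosylate F5. NaH in THF closes the oxolane by attack of the benzylic alkoxide on the primary carbon, with retention at C2, to give 11 without any Lewis acid.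

**Step 8.**
- What may go wrong: the benzylic cation may lose a proton toward C4 and be re-protonated, which would scramble C4. The C2–O1 benzylic ether may ionise, leading to epimerisation at C2 or reductive ring opening. Reversible capture of the cation by the neighbouring hydroxymethyl group would slow the reduction.
- Fallback, from 14 to 15: catalytic hydrogenolysis of the benzylic alcohol (H2, Pd/C, EtOAc/EtOH, trace AcOH, rt), which cleaves the C–O bond on the metal surface without a free cation. It relies on the cyclic benzylic ether at C2 reacting more slowly than the free, more electron-rich benzylic alcohol. No new compound is formed.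

**Step 7.**
- What may go wrong: epimerisation at C3 (and C4) by enolisation of the all-cis keto aldehyde before hydride arrives. The electron-rich aryl ketone is reduced slowly, which lengthens the exposure.
- Fallback, from 11 to 14: ozonolysis of the cyclobutene (O3, CH2Cl2/MeOH, −78 °C, titrated against an indicator dye to spare the arenes), then NaBH4 added cold to the same flask. The peroxidic cleavage products are reduced directly, so no free carbonyl compound is handled. No new isolated compound is formed.

**Step 3.**
- What may go wrong: enolisation of the transient β,γ-unsaturated aldehyde before it is reduced, causing epimerisation at the ring carbon or migration of the double bond into conjugation. Electrocyclic opening of the monocyclic formylcyclobutene is possible if it is allowed to warm.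
- Fallback, from 4 back to 7: LiAlH4 in THF at 0 °C reduces both the lactone and the masked aldehyde and gives the cis diol F6 without a free aldehyde. Oxidative lactonisation with catalytic TEMPO and PhI(OAc)2 in CH2Cl2 at rt should start at the less hindered hydroxymethyl group, the one remote from the aryl substituent, and give 7. The regioisomeric lactone would be separated.

## Further compounds

F1 | step 2 | 6,6-diethoxy-4-(l-menthyloxy)-3-oxabicyclo[3.2.0]heptan-2-one (cis-fused, anti) | CCOC1(OCC)C[C@@H]2C(=O)O[C@@H](O[C@@H]3C[C@H](C)CC[C@H]3C(C)C)[C@H]12
F2 | step 2 | 4-(l-menthyloxy)-3-oxabicyclo[3.2.0]heptane-2,6-dione | O=C1C[C@@H]2C(=O)O[C@@H](O[C@@H]3C[C@H](C)CC[C@H]3C(C)C)[C@H]12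
F3 | step 2 | 4-(l-menthyloxy)-2-oxo-3-oxabicyclo[3.2.0]hept-6-en-6-yl trifluoromethanesulfonate | O=S(=O)(OC1=C[C@@H]2C(=O)O[C@@H](O[C@@H]3C[C@H](C)CC[C@H]3C(C)C)[C@H]12)C(F)(F)F
F4 | step 5 | (R)-[(1S,4S)-4-(hydroxymethyl)-3-(2,4,5-trimethoxyphenyl)cyclobut-2-en-1-yl](3,4,5-trimethoxyphenyl)methanol | COc1cc(cc(OC)c1OC)[C@H](O)[C@H]1C=C(c2cc(OC)c(OC)cc2OC)[C@H]1CO
F5 | step 5 | {(1S,4S)-4-[(R)-hydroxy(3,4,5-trimethoxyphenyl)methyl]-2-(2,4,5-trimethoxyphenyl)cyclobut-2-en-1-yl}methyl 4-methylbenzenesulfonate | COc1cc(cc(OC)c1OC)[C@H](O)[C@H]1C=C(c2cc(OC)c(OC)cc2OC)[C@H]1COS(=O)(=O)c1ccc(C)cc1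
F0 | step 8 | none | none
F0 | step 7 | none | none
F6 | step 3 | [(1S,2S)-3-(2,4,5-trimethoxyphenyl)cyclobut-3-ene-1,2-diyl]dimethanol | OC[C@H]1C=C(c2cc(OC)c(OC)cc2OC)[C@H]1CO
A1 | alternative 1 | methyl 2-(3,4,5-trimethoxyphenyl)-4-(2,4,5-trimethoxybenzyl)-2,5-dihydrofuran-3-carboxylate | COC(=O)C1=C(Cc2cc(OC)c(OC)cc2OC)CO[C@H]1c1cc(OC)c(OC)c(OC)c1
A2 | alternative 1 | methyl 2-{(3,4,5-trimethoxyphenyl)[2-(2,4,5-trimethoxybenzyl)prop-2-en-1-yloxy]methyl}prop-2-enoate | COC(=O)C(=C)[C@@H](OCC(=C)Cc1cc(OC)c(OC)cc1OC)c1cc(OC)c(OC)c(OC)c1
A3 | alternative 2 | cis-fused 8-(3,4,5-trimethoxyphenyl)-4-(2,4,5-trimethoxyphenyl)-3,7-dioxabicyclo[3.3.0]octan-2-one (8-aryl endo, 4-aryl exo) | COc1cc(OC)c(OC)cc1[C@@H]2[C@H]1CO[C@@H](c3cc(OC)c(OC)c(OC)c3)[C@H]1C(=O)O2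
A4 | alternative 2 | 3-diazo-4-{[(3,4,5-trimethoxybenzyl)oxy]methyl}-5-(2,4,5-trimethoxyphenyl)oxolan-2-one | COc1cc(OC)c(OC)cc1[C@H]1OC(=O)C(=[N+]=[N-])[C@@H]1COCc1cc(OC)c(OC)c(OC)c1
A5 | alternative 3 | methyl 2-(3,4,5-trimethoxyphenyl)-4-(2,4,5-trimethoxybenzyl)-4,5-dihydrofuran-3-carboxylate | COc1cc(OC)c(OC)cc1C[C@H]1COC(c2cc(OC)c(OC)c(OC)c2)=C1C(=O)OC
A6 | alternative 3 | methyl 1-(3,4,5-trimethoxybenzoyl)-2-(2,4,5-trimethoxybenzyl)cyclopropane-1-carboxylate (C1 configuration immaterial) | COC(=O)C1(C(=O)c2cc(OC)c(OC)c(OC)c2)C[C@@H]1Cc1cc(OC)c(OC)cc1OC
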